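**Retrosynthetic overview**

- The acid is taken back to its ethyl ester, and the C3 bromine to an electrophilic bromination of the one ring CH of ethyl 4,5-dibromo-1-methylpyrrole-2-carboxylate.
- The pyrrole ring, the only ring, is opened at C2–C3. C2 lies between N1 and the ester carbon and is the one ring carbon that can act as an enolate, so C3 becomes a formyl carbon and the ring closes by intramolecular aldol condensation of an acyclic enaminal ester.
- C4–Br and C5–Br are not made on the pyrrole. They arrive in a tribromo three-carbon enal, Br2C=C(Br)–CHO, whose CBr2 terminus takes the sarcosinate nitrogen by vinylic substitution (N1–C5).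
- The enal is built from propargyl alcohol by alkyne C–H bromination, Br2 addition and oxidation.
- Ring order: one ring, formed in the key step; only the C3 bromination and the ester hydrolysis follow.

Key step: step 5

Assumption: the enaminal is drawn as its Z isomer (nitrogen and formyl cis, the geometry that cyclises). Either geometric isomer of this push–pull alkene should reach the same pyrrole, so the geometry delivered by step 4 is not treated as a control problem. The target has no stereocentre.

**Route**

Step 1
Reactants: 1 prop-2-yn-1-ol (propargyl alcohol)
Product: 2 3-bromoprop-2-yn-1-ol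
Conditions: NBS (1.1 equiv), AgNO3 (0.1 equiv), acetone, rt, dark
Reagents that add atoms: N-bromosuccinimide, O=C1CCC(=O)N1Br
Why: Silver-catalysed electrophilic bromination of a terminal alkyne C–H (through the silver acetylide) is a standard mild route to 1-bromoalkynes and leaves the primary alcohol untouched.

Step 2
Reactants: 2 3-bromoprop-2-yn-1-ol
Product: 3 2,3,3-tribromoprop-2-en-1-ol
Conditions: Br2 (1.05 equiv), CH2Cl2, 0 °C → rt, dark
Reagents that add atoms: bromine, BrBr
Why: Electrophilic addition of Br2 across the bromoalkyne should stop at the alkene, because the trihaloalkene is too electron-poor to add a second Br2, and the CBr2 terminus means there is no E/Z question.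

Step 3
Reactants: 3 2,3,3-tribromoprop-2-en-1-ol
Product: 4 2,3,3-tribromoprop-2-enal (tribromoacrolein)
Conditions: Dess–Martin periodinane (1.2 equiv), CH2Cl2, 0 °C → rt; pentane added, filtered through a silica plug (no aqueous work-up)
Reagents that add atoms: none
Why: Dess–Martin oxidation of a primary allylic alcohol stops at the aldehyde and does not depend on the alkene being electron-rich; the non-aqueous work-up keeps nucleophiles away from the strongly electrophilic CBr2 terminus of the enal.

Step 4
Reactants: 4 2,3,3-tribromoprop-2-enal; 5 sarcosine ethyl ester hydrochloride
Product: 7 ethyl N-[(Z)-1,2-dibromo-3-oxoprop-1-enyl]-N-methylglycinate, via sarcosine ethyl ester free base 6 (not isolated)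
Conditions: 5, cold aq. K2CO3/CH2Cl2, organic layer dried (Na2SO4); this solution of 6 (1.0 equiv) added dropwise to 4, iPr2NEt (1.1 equiv), CH2Cl2, −40 → 0 °C; Et2O added, salt filtered off, concentrated; crude 7 used at once
Reagents that add atoms: none
Why: Nucleophilic vinylic substitution (addition–elimination) of the secondary amine at the beta carbon of the beta,beta-dibromo enal, activated by the formyl group, should stop after one displacement because the product is a push–pull enaminal that is far less electrophilic than 4; the amine is used chloride-free and in one equivalent so that neither halide exchange nor a second displacement at the activated vinylic carbon is invited, and the hindered tertiary amine only takes up HBr.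

Step 5
Reactants: 7 ethyl N-[(Z)-1,2-dibromo-3-oxoprop-1-enyl]-N-methylglycinate
Product: 9 ethyl 4,5-dibromo-1-methyl-1H-pyrrole-2-carboxylate, via cyclic aldol adduct 8 (not isolated)
Conditions: K2CO3 (anhydrous, 1.5 equiv), 4 Å molecular sieves, DMF, 0 °C → rt (50 °C if the dehydration lags)
Reagents that add atoms: none
Why: Carbonate reversibly removes a proton from the N–CH2–CO2Et carbon, the only acidic C–H of 7 (its nitrogen is a vinylogous formamide nitrogen, so the methylene is activated like that of an N-acyl glycinate), and the ester enolate adds to the formyl carbon to form the C2–C3 bond; the aldol 8 then loses water across C2–C3 by an E1cB elimination that is irreversible because it creates the aromatic pyrrole. The closest known reaction type is the base-mediated cyclocondensation of N-(3-oxoprop-1-enyl) glycinates, obtained from beta-halovinyl aldehydes and glycine or sarcosine esters, to pyrrole-2-carboxylates. The single ring closes in a 5-(enolexo)-exo-trig mode once the formyl group twists out of the enaminal plane and turns its π* orbital towards the enolate carbon. The two stereocentres of 8 (C2 and C3) form without control and are both erased by the dehydration, so no element of stereocontrol is needed. The selectivity required is chemoselectivity: C–C bond formation at the formyl carbon must be faster than displacement or hydrolysis of the bromide on the nitrogen-bearing carbon, and this is secured by the intramolecular five-membered closure, by a non-nucleophilic anhydrous base, and by sieves that take up the water released. The low rotational barrier of the push–pull C=C bond makes the reactive geometry (nitrogen and formyl cis) available from either isomer, and once the ring is aromatic the C5–Br bond is an ordinary, inert bromopyrrole bond.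

Step 6
Reactants: 9 ethyl 4,5-dibromo-1-methyl-1H-pyrrole-2-carboxylate
Product: 10 ethyl 3,4,5-tribromo-1-methyl-1H-pyrrole-2-carboxylate
Conditions: Br2 (1.2 equiv), NaOAc (1.5 equiv), AcOH, rt → 50 °C, dark
Reagents that add atoms: bromine, BrBr
Why: Electrophilic aromatic bromination can only occur at C3, the single unsubstituted ring position, and the N-methylpyrrole should remain nucleophilic enough despite the ester and two bromines; NaOAc buffers the HBr so that acid-promoted bromine migration is suppressed.

Step 7
Reactants: 10 ethyl 3,4,5-tribromo-1-methyl-1H-pyrrole-2-carboxylate
Product: 12 3,4,5-tribromo-1-methyl-1H-pyrrole-2-carboxylic acid, via lithium carboxylate 11 (not isolated)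
Conditions: LiOH·H2O (3 equiv), THF/H2O 3:1, 40 °C; then 1 M HCl, 0 °C, to pH 2
Reagents that add atoms: lithium hydroxide, [Li+].[OH-]
Why: Saponification of the ethyl ester (acyl–oxygen cleavage by hydroxide) followed by cold acidification should give the acid, since C–Br bonds on the electron-rich pyrrole do not undergo substitution by hydroxide and brief cold acidification avoids protodecarboxylation.

**Compound list**

1 | prop-2-yn-1-ol (propargyl alcohol) | C#CCO | starting material
2 | 3-bromoprop-2-yn-1-ol | OCC#CBr | intermediate
3 | 2,3,3-tribromoprop-2-en-1-ol | OCC(Br)=C(Br)Br | intermediate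
4 | 2,3,3-tribromoprop-2-enal (tribromoacrolein) | O=CC(Br)=C(Br)Br | intermediate
5 | sarcosine ethyl ester hydrochloride (ethyl N-methylglycinate hydrochloride) | CNCC(=O)OCC.Cl | starting material
6 | sarcosine ethyl ester, free base (ethyl N-methylglycinate) | CNCC(=O)OCC | intermediate
7 | ethyl N-[(Z)-1,2-dibromo-3-oxoprop-1-enyl]-N-methylglycinate | CCOC(=O)CN(C)/C(Br)=C(Br)\C=O | intermediate
8 | ethyl 4,5-dibromo-3-hydroxy-1-methyl-2,3-dihydro-1H-pyrrole-2-carboxylate (racemic, both C2/C3 diastereomers) | CCOC(=O)C1C(O)C(Br)=C(Br)N1C | intermediate
9 | ethyl 4,5-dibromo-1-methyl-1H-pyrrole-2-carboxylate | CCOC(=O)c1cc(Br)c(Br)n1C | intermediate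
10 | ethyl 3,4,5-tribromo-1-methyl-1H-pyrrole-2-carboxylate | CCOC(=O)c1c(Br)c(Br)c(Br)n1C | intermediate
11 | lithium 3,4,5-tribromo-1-methyl-1H-pyrrole-2-carboxylate | Cn1c(Br)c(Br)c(Br)c1C(=O)[O-].[Li+] | intermediate
12 | 3,4,5-tribromo-1-methyl-1H-pyrrole-2-carboxylic acid | Cn1c(Br)c(Br)c(Br)c1C(=O)O | target

**Step count**

Total steps: 7. Longest linear sequence: 7 steps (1 → 12); the sarcosinate 5 enters at step 4.

**Steps most likely to fail, with fallbacks**

Step 5 (key step). The risk is that enolisation of the glycinate methylene is slower than loss of the bromide on the nitrogen-bearing carbon. That bromide could be hydrolysed by the water released in the condensation, or displaced by carbonate or by dimethylamine arising from DMF, so the open chain would be consumed before it closes. The fallback sets out from 7 and splits the closure into an irreversible low-temperature aldol addition and a separate elimination. Compound 7 is added to LiN(SiMe3)2 (1.05 equiv) in THF at −78 °C, where deprotonation is fast and no water or nucleophile is present. The lithium ester enolate should close at once to lithium ethyl 4,5-dibromo-1-methyl-3-oxido-2,3-dihydro-1H-pyrrole-2-carboxylate F1. Methanesulfonyl chloride is added at −78 °C to trap the alkoxide as ethyl 4,5-dibromo-1-methyl-3-(methylsulfonyloxy)-2,3-dihydro-1H-pyrrole-2-carboxylate F2. Et3N at 0 °C → rt then eliminates methanesulfonic acid across C2–C3, and the sequence comes back to the route at 9.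

Step 4. The risks are a second amine displacing the remaining bromide of 7 (ketene aminal formation), the amine being held up at the formyl group, and hydrolysis of the bromo enamine unit to the amide during isolation. The fallback sets out from 5 and uses a three-carbon unit with no leaving group on the nitrogen-bearing carbon, so that C5–Br is introduced later by electrophilic bromination. Compound 5 is condensed with commercial 2-bromomalonaldehyde (O=CC(Br)C=O) and NaOAc in EtOH at rt to give the stable vinylogous formamide ethyl N-[(Z)-2-bromo-3-oxoprop-1-enyl]-N-methylglycinate F3. K2CO3 in DMF at 60 °C should effect the same C2–C3 aldol closure, after rotation about the push–pull double bond, through ethyl 4-bromo-3-hydroxy-1-methyl-2,3-dihydro-1H-pyrrole-2-carboxylate F4 to ethyl 4-bromo-1-methyl-1H-pyrrole-2-carboxylate F5. NBS (1.05 equiv) in THF at 0 °C should then brominate the free alpha position C5 in preference to C3, and the sequence comes back to the route at 9.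

Step 6. The risk is that the ring of 9, deactivated by the ester and two bromines, substitutes too slowly at C3, leaving time for acid-promoted bromine migration or protodebromination. The fallback sets out from 9 and replaces electrophilic substitution by deprotonative metalation. TMPMgCl·LiCl (1.2 equiv) in THF at −40 °C should remove the C3 proton, the only ring proton, which is acidified by the flanking ester and C4–Br, to give ethyl 4,5-dibromo-3-(chloromagnesio)-1-methyl-1H-pyrrole-2-carboxylate F6. Quenching with 1,2-dibromotetrachloroethane (BrC(Cl)(Cl)C(Cl)(Cl)Br) delivers the bromine to C3, and the sequence comes back to the route at 10.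

Further compounds
F1 | step 5 | lithium ethyl 4,5-dibromo-1-methyl-3-oxido-2,3-dihydro-1H-pyrrole-2-carboxylate | CCOC(=O)C1C([O-])C(Br)=C(Br)N1C.[Li+]
F2 | step 5 | ethyl 4,5-dibromo-1-methyl-3-(methylsulfonyloxy)-2,3-dihydro-1H-pyrrole-2-carboxylate | CCOC(=O)C1C(OS(C)(=O)=O)C(Br)=C(Br)N1C
F3 | step 4 | ethyl N-[(Z)-2-bromo-3-oxoprop-1-enyl]-N-methylglycinate | CCOC(=O)CN(C)/C=C(Br)/C=O
F4 | step 4 | ethyl 4-bromo-3-hydroxy-1-methyl-2,3-dihydro-1H-pyrrole-2-carboxylate | CCOC(=O)C1C(O)C(Br)=CN1C
F5 | step 4 | ethyl 4-bromo-1-methyl-1H-pyrrole-2-carboxylate | CCOC(=O)c1cc(Br)cn1C
F6 | step 6 | ethyl 4,5-dibromo-3-(chloromagnesio)-1-methyl-1H-pyrrole-2-carboxylate | CCOC(=O)c1c([Mg]Cl)c(Br)c(Br)n1C
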